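**Conventions.** Chroman and chromene atoms are numbered O1, C2–C8a. Isoflavone atoms are always called "isoflavone C2, C3, C4". In the open-chain ring B precursors the carbon bearing the acetic ester arm is C1.

## Analysis of the target

Target 24 is an isoflavone: a 5,7-dihydroxy-4H-chromen-4-one (rings A and C) whose C3 is bonded to C8 of a 5-hydroxy-2H-chromene, so ring B is an unsymmetrical 1,2,3,4-tetrasubstituted benzene fused to a pyran ring. The only stereocentre is chromene C2, a quaternary carbon carrying methyl, hydroxymethyl, the ring oxygen O1 and the alkene carbon C3. It is S, and because nothing else is stereogenic it has to be set by absolute control. The sensitive functions are the 2H-chromene, three free phenols, the base-sensitive pyranone of ring C and a neopentylic primary alcohol. The chromene is an allylic, benzylic tertiary aryl ether that ionises under acid and can open electrocyclically to an ortho-quinone methide, which would erase the stereocentre. The difficulty lies in an oxygenated quaternary stereocentre with no neighbouring functional handle, a contiguously substituted ring B, and a C–C bond from isoflavone C3 to an aryl carbon flanked by the ring oxygen. The strategy rests on ring C: it is bounded by the threefold-symmetric phloroglucinol ring A, the carbonyl C4, the aryl-bearing C3 and the one-carbon unit C2, so ring A, an arylacetic acid carrying ring B and a formyl equivalent can converge on it in one vessel. A second feature serves the end game: the phenol at C5 is ortho to C4a, so the C3=C4 alkene can be introduced last by dehydrogenating a chroman that tolerates the Lewis-acidic ring C construction.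

## Retrosynthetic reasoning

**24 ⇒ 23.** The last bond cut is the acyl C–O bond of a primary acetate. The acetate is needed in the two preceding steps and its removal needs only mild methanolysis, which the pyranone and the chromene tolerate.

**23 ⇒ 22.** The C3=C4 alkene of the chromene is traced back to the saturated chroman 22. The chromene would ionise at its allylic tertiary ether under the Lewis acid of the ring C construction, whereas the chroman should not. The forward step is a dehydrogenation by hydride abstraction at C4, which the C5 phenol and O1 make easy. The acetate keeps the hydroxymethyl group from adding across the intermediate quinone methide.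

**22 ⇒ 18 + 19 + 20.** This is the key disconnection. Ring C is cut at isoflavone C4–C4a, C3–C2 and C2–O1, giving the arylacetic acid 18, phloroglucinol 19 and N,N-dimethylformamide 20. The cut is placed here because 19 is symmetric, so acylation has no regiochemical question, and because ring A then needs no protecting groups. The forward reaction must C-acylate 19 with 18, formylate the resulting methylene and close the pyranone without disturbing the tertiary ether or the acetate.

**18 ⇒ 17 ⇒ 16 ⇒ 15.** The acid and the C5 phenol are traced back to a benzyl ester and a silyl ether, and the acetate to the primary alcohol 15. The benzyl ester is chosen because hydrogenolysis frees the acid without touching the acetate, which hydrolysis could not do.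

**15 ⇒ 13 (through 14).** The hydroxymethyl carbon is traced back to the internal carbon of a vinyl group. Oxidative cleavage gives aldehyde 14, which cannot epimerise because its α-carbon is quaternary, and reduction gives 15.

**13 ⇒ 12.** The chroman is cut at O1–C2. In the forward direction the phenol of 12 attacks the more substituted terminus of a π-allylpalladium complex under a chiral diphosphine. This closes the pyran ring and sets the only stereocentre under catalyst control.

**12 ⇒ 11 ⇒ 6 + 9.** The carbonate comes from allylic alcohol 11. Its side chain is cut between the homobenzylic CH2 and the methyl-bearing alkene carbon, giving styrene 6 (as its hydroboration product 10) and the Z-iodide 9. The alkene geometry is thereby bought with 9 and not made by an olefination that would give mixtures.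

**6 ⇒ 5 ⇒ 4.** The vinyl group comes from a formyl group by methylenation. The formyl group is placed by a phenoxide-directed ortho-formylation of 4, where C3 is the only free position ortho to the only free phenol.

**4 ⇒ 3 ⇒ 2 ⇒ 1.** The two phenols of 2,4-dihydroxyphenylacetic acid 1 are told apart by lactonisation. Only the ortho hydroxyl can form the five-membered lactone 2, the remaining phenol is silylated to 3, and alcoholysis then frees the ortho phenol in 4.

**9 ⇒ 7 (through 8).** The Z-iodide is cut at C–I and traced to but-2-yn-1-ol 7 through the cyclic alkenylalanate 8, which fixes the geometry.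

## Alternatives that were turned down

**Alternative 1:** The pyran ring is cut at C3–C4 and O1–C2, and a temporary C4–O–CH2 bridge to C2 is accepted. In the forward step a chiral Brønsted acid would condense a brominated salicylaldehyde with an allylic alcohol bearing a 1,1-disubstituted alkene to an O-allyl oxocarbenium ion. The alkene terminus would add to the benzylic carbon while the phenol oxygen captures the tertiary carbon, giving the bridged chroman A1, (2S,4S)-8-bromo-2-methyl-5-[(triisopropylsilyl)oxy]-3,4-dihydro-2H-4,2-(epoxymethano)chromene.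
- For it: two simple pieces give the pyran ring and the stereocentre in one step, and opening the bridge by elimination would later deliver both the C3=C4 alkene and the free hydroxymethyl group. On step count and on avoiding any oxidant near the phenols it is stronger than the chosen route.
- Against it: the stereocentre forms at the carbon farthest from the ion-paired oxocarbenium centre, so facial control by the counter-anion has to be relayed through a tether. The bridge opening needs forcing acid or base on an aryl bromide. The bromide of A1 must then be cross-coupled to a 3-halogenated, phenol-protected chromone, which brings back protecting groups on ring A and carries the fragile chromene through several steps.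
- In its place the chosen strategy offers a stereocentre set at the reacting allyl terminus by an exchangeable ligand, and ring A attached without protection or cross-coupling.

**Alternative 2:** The chromene is cut at C8a–O1. In the forward step the tertiary alkoxide of a Z-alkenyl alcohol would couple with the neighbouring aryl bromide under palladium catalysis to close the pyran ring, giving A2, (2S)-2-{[(tert-butyldimethylsilyl)oxy]methyl}-8-chloro-5-(methoxymethoxy)-2-methyl-2H-chromene.
- For it: the stereocentre is made on an acyclic tertiary alcohol before ring closure and no bond to it is touched afterwards. The alkene is in place from the start, so no late dehydrogenation is needed. On both points it is stronger than the chosen route.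
- Against it: it needs an arene with adjacent bromine and chlorine, an acetal-protected phenol and a Z-alkenyl chain. Reductive elimination of a tertiary alkoxide from a di-ortho-substituted arylpalladium is the most demanding case of C–O coupling. The Z-allylic tertiary alcohol can ionise or eliminate. The remaining chloride of A2, ortho to the new ether, must be coupled to a protected chromone, and the acetal must be removed by acid in the presence of the chromene.
- In its place the chosen strategy accepts one late oxidation but keeps the chromene out of all but the last two steps and installs ring A by a protecting-group-free condensation.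

**Alternative 3:** A chroman is cut at C2–C3. In the forward step a potassium amide base would deprotonate an O-aryl lactic ester bearing an ortho 2-bromoethyl arm. The enolate, chiral only through its twisted aryl C–O axis, would displace the primary bromide in a 6-exo-tet alkylation before it racemises, giving A3, tert-butyl (2S)-8-bromo-5-(methoxymethoxy)-2-methyl-3,4-dihydro-2H-chromene-2-carboxylate.
- For it: the chirality comes from a cheap hydroxy acid, and one C–C bond formation gives the ring and the quaternary centre. It reaches a chroman of the kind of 13 in fewer steps than the chosen route.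
- Against it: the stereochemical information survives only as a short-lived conformational chirality. Its retention depends on the rotation barrier about the C–O axis relative to the alkylation rate, which this substitution pattern must happen to provide and which no ligand change can tune. E2 loss of HBr from the bromoethyl arm competes. A3 still needs ester reduction, conversion of the bromide into the acetic acid arm or a cross-coupling, and the same late dehydrogenation.
- In its place the chosen strategy offers ligand-controlled selectivity with either enantiomer available, and the acetic acid arm present from the first step.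

Key step: step 14

**Assumption:** the (R,R) enantiomer of the diphosphine ligand in step 9 is taken to convert the Z-carbonate 12 into the (2S) chroman. The sense of induction has to be confirmed on the first run, and the (S,S) ligand is used instead if it is opposite, with no other change.

## Route

Step 1
Reactants: 1 2,4-dihydroxyphenylacetic acid
Product: 2 6-hydroxy-1-benzofuran-2(3H)-one
Conditions: p-TsOH·H2O (5 mol%), toluene, reflux, Dean–Stark trap
Reagents that add atoms: none
Why: Acid-catalysed lactonisation with azeotropic removal of water; only the ortho hydroxyl can reach the carboxyl group (five-membered ring), so the two phenols are differentiated without relying on a selective protection.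

Step 2
Reactants: 2 6-hydroxy-1-benzofuran-2(3H)-one
Product: 3 6-[(triisopropylsilyl)oxy]-1-benzofuran-2(3H)-one
Conditions: iPr3SiOSO2CF3 (1.1 equiv), 2,6-lutidine (1.5 equiv), CH2Cl2, −78 → 0 °C
Reagents that add atoms: triisopropylsilyl trifluoromethanesulfonate, CC(C)[Si](OS(=O)(=O)C(F)(F)F)(C(C)C)C(C)C
Why: O-Silylation of the single free phenol with a silyl triflate and a hindered, non-nucleophilic base, which neither opens the aryl lactone nor alkylates its acidic methylene; any silyl ketene acetal formed reverts on aqueous work-up.

Step 3
Reactants: 3 6-[(triisopropylsilyl)oxy]-1-benzofuran-2(3H)-one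
Product: 4 benzyl 2-{2-hydroxy-4-[(triisopropylsilyl)oxy]phenyl}acetate
Conditions: BnOH (10 equiv), (+)-camphor-10-sulfonic acid (10 mol%), CH2Cl2, rt → 40 °C
Reagents that add atoms: benzyl alcohol, OCc1ccccc1
Why: Acid-catalysed alcoholysis (transesterification) of the activated aryl lactone, driven by excess alcohol, frees the C2 phenol as the only free hydroxyl; the benzyl ester is chosen because hydrogenolysis can later remove it without touching an acetate.

Step 4
Reactants: 4 benzyl 2-{2-hydroxy-4-[(triisopropylsilyl)oxy]phenyl}acetate
Product: 5 benzyl 2-{3-formyl-2-hydroxy-4-[(triisopropylsilyl)oxy]phenyl}acetate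
Conditions: MgCl2 (2 equiv), Et3N (4 equiv), (CH2O)n (6 equiv), MeCN, reflux; then 1 M HCl
Reagents that add atoms: formaldehyde (as paraformaldehyde), C=O
Why: Magnesium-mediated ortho-formylation of a phenol (Casnati–Skattebøl type): formaldehyde is delivered within the magnesium phenoxide only ortho to oxygen, and C3 is the only free ortho position because C1 carries the ester arm; a second formaldehyde oxidises the hydroxymethyl intermediate by hydride transfer.

Step 5
Reactants: 5 benzyl 2-{3-formyl-2-hydroxy-4-[(triisopropylsilyl)oxy]phenyl}acetate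
Product: 6 benzyl 2-{3-ethenyl-2-hydroxy-4-[(triisopropylsilyl)oxy]phenyl}acetate
Conditions: Ph3PCH3Br (3 equiv), NaN(SiMe3)2 (2.9 equiv), THF, 0 °C → rt, short reaction time
Reagents that add atoms: methyltriphenylphosphonium bromide, C[P+](c1ccccc1)(c1ccccc1)c1ccccc1.[Br-]
Why: Wittig methylenation of the salicylaldehyde; excess ylide compensates for deprotonation of the phenol, and the low temperature and short time keep the phenoxide from closing onto the neighbouring ester.

Step 6
Reactants: 7 but-2-yn-1-ol
Product: 9 (2Z)-3-iodobut-2-en-1-ol, via cyclic alkenylalanate 8 (not isolated)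
Conditions: NaAlH2(OCH2CH2OMe)2 (1.5 equiv), THF, 0 °C → rt; then I2, −78 → 0 °C
Reagents that add atoms: iodine, II
Why: Alkoxide-directed trans-hydroalumination of the propargylic alcohol places aluminium at C3 in a five-membered ring (8) and hydride at C2; iodinolysis of the C–Al bond with retention gives the Z-iodide as a single geometric isomer.

Step 7
Reactants: 6 benzyl 2-{3-ethenyl-2-hydroxy-4-[(triisopropylsilyl)oxy]phenyl}acetate; 9 (2Z)-3-iodobut-2-en-1-ol
Product: 11 benzyl 2-{2-hydroxy-3-[(3Z)-5-hydroxy-3-methylpent-3-en-1-yl]-4-[(triisopropylsilyl)oxy]phenyl}acetate, via bis-borylated adduct 10 (not isolated)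
Conditions: 9-BBN (2.4 equiv), THF, 0 °C → rt; then 9, Pd(dppf)Cl2·CH2Cl2 (5 mol%), AsPh3 (5 mol%), powdered K3PO4 (3 equiv), DMF, 50 °C; aq. NH4Cl
Reagents that add atoms: none
Why: Anti-Markovnikov hydroboration of the styrene (the phenol is O-borylated and consumes one equivalent of borane) followed by B-alkyl Suzuki–Miyaura coupling, which keeps the Z geometry of 9; anhydrous phosphate is used so that the o-hydroxyphenylacetate is not saponified through its lactone.

Step 8
Reactants: 11 benzyl 2-{2-hydroxy-3-[(3Z)-5-hydroxy-3-methylpent-3-en-1-yl]-4-[(triisopropylsilyl)oxy]phenyl}acetate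
Product: 12 benzyl 2-{2-hydroxy-3-[(3Z)-5-[(methoxycarbonyl)oxy]-3-methylpent-3-en-1-yl]-4-[(triisopropylsilyl)oxy]phenyl}acetate
Conditions: ClCO2Me (1.2 equiv), pyridine (2 equiv), CH2Cl2, −20 → 0 °C
Reagents that add atoms: methyl chloroformate, COC(=O)Cl
Why: Chemoselective acylation of the primary allylic alcohol under pyridine catalysis; the phenol is flanked by two ortho substituents and is not ionised by pyridine, so it should react much more slowly.

Step 9
Reactants: 12 benzyl 2-{2-hydroxy-3-[(3Z)-5-[(methoxycarbonyl)oxy]-3-methylpent-3-en-1-yl]-4-[(triisopropylsilyl)oxy]phenyl}acetate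
Product: 13 benzyl 2-{(2S)-2-ethenyl-2-methyl-5-[(triisopropylsilyl)oxy]-3,4-dihydro-2H-chromen-8-yl}acetate
Conditions: Pd2(dba)3·CHCl3 (2 mol%), (1R,2R)-N,N'-bis[2-(diphenylphosphanyl)benzoyl]cyclohexane-1,2-diamine (6 mol%), AcOH (1 equiv), CH2Cl2, rt
Reagents that add atoms: none
Why: Intramolecular Tsuji–Trost asymmetric allylic etherification: ionisation of the carbonate gives a π-allylpalladium complex whose more substituted terminus is attacked by the phenol in a 6-exo closure; the chiral pocket of the C2-symmetric diphosphine selects the allyl face, and acetic acid speeds π–σ–π equilibration so that the faster-cyclising diastereomeric complex is funnelled to the (2S) chroman (Curtin–Hammett control).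

Step 10
Reactants: 13 benzyl 2-{(2S)-2-ethenyl-2-methyl-5-[(triisopropylsilyl)oxy]-3,4-dihydro-2H-chromen-8-yl}acetate
Product: 15 benzyl 2-{(2S)-2-(hydroxymethyl)-2-methyl-5-[(triisopropylsilyl)oxy]-3,4-dihydro-2H-chromen-8-yl}acetate, via chroman-2-carbaldehyde 14 (not isolated)
Conditions: O3 (to first persistence of the alkene end point), CH2Cl2/MeOH 4:1, −78 °C; then NaBH4, −78 → 0 °C
Reagents that add atoms: ozone, [O-][O+]=O
Why: Ozonolysis of the only alkene gives aldehyde 14, whose α-carbon is quaternary and cannot epimerise, and reduction in the same flask with NaBH4 at low temperature leaves the benzyl ester untouched; the silyl ether keeps the arene from competing for ozone.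

Step 11
Reactants: 15 benzyl 2-{(2S)-2-(hydroxymethyl)-2-methyl-5-[(triisopropylsilyl)oxy]-3,4-dihydro-2H-chromen-8-yl}acetate
Product: 16 benzyl 2-{(2S)-2-(acetoxymethyl)-2-methyl-5-[(triisopropylsilyl)oxy]-3,4-dihydro-2H-chromen-8-yl}acetate
Conditions: Ac2O (1.5 equiv), pyridine, DMAP (5 mol%), CH2Cl2, 0 °C → rt
Reagents that add atoms: acetic anhydride, CC(=O)OC(C)=O
Why: DMAP-catalysed acetylation of the neopentylic alcohol; the acetate shields it from acylation and from the Vilsmeier-type reagent in step 14 and from adding to the quinone methide in step 15, and it is removable at the end under mild methanolysis.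

Step 12
Reactants: 16 benzyl 2-{(2S)-2-(acetoxymethyl)-2-methyl-5-[(triisopropylsilyl)oxy]-3,4-dihydro-2H-chromen-8-yl}acetate
Product: 17 benzyl 2-[(2S)-2-(acetoxymethyl)-5-hydroxy-2-methyl-3,4-dihydro-2H-chromen-8-yl]acetate
Conditions: Bu4NF (1.1 equiv), AcOH (1.2 equiv), THF, 0 °C
Reagents that add atoms: none
Why: Fluoride cleavage of the aryl silyl ether, buffered with acetic acid so that the phenoxide released does not attack the acetate or the benzyl ester.

Step 13
Reactants: 17 benzyl 2-[(2S)-2-(acetoxymethyl)-5-hydroxy-2-methyl-3,4-dihydro-2H-chromen-8-yl]acetate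
Product: 18 2-[(2S)-2-(acetoxymethyl)-5-hydroxy-2-methyl-3,4-dihydro-2H-chromen-8-yl]acetic acid
Conditions: H2 (1 atm), 10% Pd/C, EtOAc, rt
Reagents that add atoms: none
Why: Hydrogenolysis of the benzyl ester; no alkene or other reducible group is left, the acetate and the tertiary ether are inert, and the acid is isolated by filtration and evaporation.

Step 14
Reactants: 18 2-[(2S)-2-(acetoxymethyl)-5-hydroxy-2-methyl-3,4-dihydro-2H-chromen-8-yl]acetic acid; 19 phloroglucinol (benzene-1,3,5-triol); 20 N,N-dimethylformamide
Product: 22 [(2S)-8-(5,7-dihydroxy-4-oxo-4H-chromen-3-yl)-5-hydroxy-2-methyl-3,4-dihydro-2H-chromen-2-yl]methyl acetate, via deoxybenzoin 21 (not isolated)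
Conditions: 19 (1.1 equiv), BF3·OEt2 (neat, excess), 75 °C; cool to 10 °C, add 20, then MeSO2Cl (3 equiv) in 20, 55 → 70 °C; pour into cold aq. NaOAc
Reagents that add atoms: none
Why: BF3·OEt2 turns the arylacetic acid into an acylating species that attacks phloroglucinol (Friedel–Crafts C-acylation, any O-acyl product rearranging under the same conditions), giving deoxybenzoin 21 as its boron chelate. DMF and MeSO2Cl then form a Vilsmeier-type iminium reagent that formylates the activated methylene of 21. The chelated ortho hydroxyl closes ring C by 6-exo-trig addition to the iminium carbon (equivalently a 6-endo-trig conjugate addition to the enaminone tautomer) and dimethylamine is lost, so that isoflavone C4–C4a, C3–C2 and C2–O1 are formed in one vessel. The closest known reaction type is the one-pot deoxybenzoin route to isoflavones (boron trifluoride-mediated acylation of a phenol with an arylacetic acid, then DMF and a sulfonyl chloride). No stereocentre is formed; the existing C2 centre has no acidic hydrogen, and ionisation of its O–C bond is disfavoured by the electron-withdrawing acetoxymethyl group. The selectivity needed is C-acylation on ring A and not on ring B or at oxygen: phloroglucinol is far more nucleophilic than the mono-phenolic ring B, its three carbons are equivalent so no regioisomer can arise, and the first acyl group deactivates it against a second. The saturated chroman stands in for the acid-labile chromene, and the acetate keeps the primary alcohol from being esterified, formylated or sulfonylated.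

Step 15
Reactants: 22 [(2S)-8-(5,7-dihydroxy-4-oxo-4H-chromen-3-yl)-5-hydroxy-2-methyl-3,4-dihydro-2H-chromen-2-yl]methyl acetate
Product: 23 [(2S)-8-(5,7-dihydroxy-4-oxo-4H-chromen-3-yl)-5-hydroxy-2-methyl-2H-chromen-2-yl]methyl acetate
Conditions: DDQ (1.2 equiv), 1,4-dioxane, 50–80 °C, dark, argon
Reagents that add atoms: none
Why: DDQ abstracts hydride from the benzylic C4; the cation is stabilised by the ortho phenol at C5 (ortho-quinone methide) and by O1, and loss of a C3 proton gives the C3=C4 alkene, while the quaternary C2 blocks further oxidation to a benzopyrylium ion. The reaction is run in the dark at the lowest workable temperature because 2H-chromenes can racemise by electrocyclic ring-opening.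

Step 16
Reactants: 23 [(2S)-8-(5,7-dihydroxy-4-oxo-4H-chromen-3-yl)-5-hydroxy-2-methyl-2H-chromen-2-yl]methyl acetate
Product: 24 5,7-dihydroxy-3-[(2S)-5-hydroxy-2-(hydroxymethyl)-2-methyl-2H-chromen-8-yl]-4H-chromen-4-one (CNP0141863.1)
Conditions: K2CO3 (3 equiv), MeOH, 0 °C → rt, dark; aq. NH4Cl
Reagents that add atoms: none
Why: Base-mediated methanolysis (transesterification) of the primary acetate; the conditions should be mild enough for the pyranone ring and the chromene, and the stereocentre bears no acidic hydrogen.

## Compound list

1 | 2,4-dihydroxyphenylacetic acid | O=C(O)Cc1ccc(O)cc1O | starting material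
2 | 6-hydroxy-1-benzofuran-2(3H)-one | O=C1Cc2ccc(O)cc2O1 | intermediate
3 | 6-[(triisopropylsilyl)oxy]-1-benzofuran-2(3H)-one | O=C1Cc2ccc(O[Si](C(C)C)(C(C)C)C(C)C)cc2O1 | intermediate
4 | benzyl 2-{2-hydroxy-4-[(triisopropylsilyl)oxy]phenyl}acetate | O=C(Cc1ccc(O[Si](C(C)C)(C(C)C)C(C)C)cc1O)OCc1ccccc1 | intermediate
5 | benzyl 2-{3-formyl-2-hydroxy-4-[(triisopropylsilyl)oxy]phenyl}acetate | O=C(Cc1ccc(O[Si](C(C)C)(C(C)C)C(C)C)c(C=O)c1O)OCc1ccccc1 | intermediate
6 | benzyl 2-{3-ethenyl-2-hydroxy-4-[(triisopropylsilyl)oxy]phenyl}acetate | O=C(Cc1ccc(O[Si](C(C)C)(C(C)C)C(C)C)c(C=C)c1O)OCc1ccccc1 | intermediate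
7 | but-2-yn-1-ol | CC#CCO | starting material
8 | sodium 2,2-bis(2-methoxyethoxy)-3-methyl-2,5-dihydro-1,2-oxaaluminol-2-uide (cyclic alkenylalanate) | CC1=CCO[Al-]1(OCCOC)OCCOC.[Na+] | intermediate
9 | (2Z)-3-iodobut-2-en-1-ol | C/C(I)=C/CO | intermediate
10 | benzyl 2-{2-[(9-borabicyclo[3.3.1]nonan-9-yl)oxy]-3-[2-(9-borabicyclo[3.3.1]nonan-9-yl)ethyl]-4-[(triisopropylsilyl)oxy]phenyl}acetate | O=C(OCc1ccccc1)Cc1ccc(O[Si](C(C)C)(C(C)C)C(C)C)c(CCB2C3CCCC2CCC3)c1OB1C2CCCC1CCC2 | intermediate
11 | benzyl 2-{2-hydroxy-3-[(3Z)-5-hydroxy-3-methylpent-3-en-1-yl]-4-[(triisopropylsilyl)oxy]phenyl}acetate | C/C(CCc1c(O)c(CC(=O)OCc2ccccc2)ccc1O[Si](C(C)C)(C(C)C)C(C)C)=C/CO | intermediate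
12 | benzyl 2-{2-hydroxy-3-[(3Z)-5-[(methoxycarbonyl)oxy]-3-methylpent-3-en-1-yl]-4-[(triisopropylsilyl)oxy]phenyl}acetate | C/C(CCc1c(O)c(CC(=O)OCc2ccccc2)ccc1O[Si](C(C)C)(C(C)C)C(C)C)=C/COC(=O)OC | intermediate
13 | benzyl 2-{(2S)-2-ethenyl-2-methyl-5-[(triisopropylsilyl)oxy]-3,4-dihydro-2H-chromen-8-yl}acetate | C[C@@]1(C=C)CCc2c(O[Si](C(C)C)(C(C)C)C(C)C)ccc(CC(=O)OCc3ccccc3)c2O1 | intermediate
14 | benzyl 2-{(2S)-2-formyl-2-methyl-5-[(triisopropylsilyl)oxy]-3,4-dihydro-2H-chromen-8-yl}acetate | C[C@@]1(C=O)CCc2c(O[Si](C(C)C)(C(C)C)C(C)C)ccc(CC(=O)OCc3ccccc3)c2O1 | intermediate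
15 | benzyl 2-{(2S)-2-(hydroxymethyl)-2-methyl-5-[(triisopropylsilyl)oxy]-3,4-dihydro-2H-chromen-8-yl}acetate | C[C@@]1(CO)CCc2c(O[Si](C(C)C)(C(C)C)C(C)C)ccc(CC(=O)OCc3ccccc3)c2O1 | intermediate
16 | benzyl 2-{(2S)-2-(acetoxymethyl)-2-methyl-5-[(triisopropylsilyl)oxy]-3,4-dihydro-2H-chromen-8-yl}acetate | C[C@@]1(COC(C)=O)CCc2c(O[Si](C(C)C)(C(C)C)C(C)C)ccc(CC(=O)OCc3ccccc3)c2O1 | intermediate
17 | benzyl 2-[(2S)-2-(acetoxymethyl)-5-hydroxy-2-methyl-3,4-dihydro-2H-chromen-8-yl]acetate | C[C@@]1(COC(C)=O)CCc2c(O)ccc(CC(=O)OCc3ccccc3)c2O1 | intermediate
18 | 2-[(2S)-2-(acetoxymethyl)-5-hydroxy-2-methyl-3,4-dihydro-2H-chromen-8-yl]acetic acid | C[C@@]1(COC(C)=O)CCc2c(O)ccc(CC(=O)O)c2O1 | intermediate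
19 | phloroglucinol (benzene-1,3,5-triol) | Oc1cc(O)cc(O)c1 | starting material
20 | N,N-dimethylformamide | CN(C)C=O | starting material
21 | {(2S)-5-hydroxy-2-methyl-8-[2-oxo-2-(2,4,6-trihydroxyphenyl)ethyl]-3,4-dihydro-2H-chromen-2-yl}methyl acetate (deoxybenzoin) | C[C@@]1(COC(C)=O)CCc2c(O)ccc(CC(=O)c3c(O)cc(O)cc3O)c2O1 | intermediate
22 | [(2S)-8-(5,7-dihydroxy-4-oxo-4H-chromen-3-yl)-5-hydroxy-2-methyl-3,4-dihydro-2H-chromen-2-yl]methyl acetate | C[C@@]1(COC(C)=O)CCc2c(O)ccc(-c3coc4cc(O)cc(O)c4c3=O)c2O1 | intermediate
23 | [(2S)-8-(5,7-dihydroxy-4-oxo-4H-chromen-3-yl)-5-hydroxy-2-methyl-2H-chromen-2-yl]methyl acetate | C[C@@]1(COC(C)=O)C=Cc2c(O)ccc(-c3coc4cc(O)cc(O)c4c3=O)c2O1 | intermediate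
24 | 5,7-dihydroxy-3-[(2S)-5-hydroxy-2-(hydroxymethyl)-2-methyl-2H-chromen-8-yl]-4H-chromen-4-one (CNP0141863.1) | C[C@@]1(CO)C=Cc2c(O)ccc(-c3coc4cc(O)cc(O)c4c3=O)c2O1 | target

## Step count and least certain steps

Total step count: 16. Longest linear sequence: 15 steps (1 to 24 through steps 1–5 and 7–16); step 6 prepares fragment 9.

**Step 14 (key step).** The most likely failure is reversible ionisation of the tertiary aryl ether in hot BF3·OEt2, which would erode the configuration at C2 or open the pyran ring. Acyl transfer from the acetate and incomplete formylative closure are lesser risks.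

Fallback, setting out from 18 and returning at 22: the acid 18 would be converted in situ into its mixed anhydride with (CF3CO)2O in CH2Cl2 at 0 °C and used to acylate 1,3,5-tris(benzyloxy)benzene without any Lewis acid. After a bicarbonate work-up, which removes any phenol trifluoroacetate, this should give {(2S)-5-hydroxy-2-methyl-8-{2-oxo-2-[2,4,6-tris(benzyloxy)phenyl]ethyl}-3,4-dihydro-2H-chromen-2-yl}methyl acetate F1. Hydrogenolysis (H2, Pd/C, EtOAc) would give deoxybenzoin 21, now isolated. Ring C would then be closed under neutral conditions with Me2NCH(OMe)2 in THF at 60 °C (enaminone formation and cyclisation) to give 22.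

**Step 15.** The free phenols of rings A and B may be over-oxidised, the quinone methide may be trapped by adventitious nucleophiles, and the product may lose optical purity through thermal or photochemical electrocyclic ring-opening if the temperature has to be raised.

Fallback, setting out from 22 and returning at 24: peracetylation (Ac2O, pyridine, DMAP) would give [(2S)-5-acetoxy-8-(5,7-diacetoxy-4-oxo-4H-chromen-3-yl)-2-methyl-3,4-dihydro-2H-chromen-2-yl]methyl acetate F2. Radical bromination of the only benzylic methylene (N-bromosuccinimide, AIBN, PhCF3, 80 °C) would give [(2S)-5-acetoxy-4-bromo-8-(5,7-diacetoxy-4-oxo-4H-chromen-3-yl)-2-methyl-3,4-dihydro-2H-chromen-2-yl]methyl acetate F3 as a mixture of C4 epimers. Elimination with DBU in THF would give [(2S)-5-acetoxy-8-(5,7-diacetoxy-4-oxo-4H-chromen-3-yl)-2-methyl-2H-chromen-2-yl]methyl acetate F4. Global methanolysis with K2CO3 in MeOH then gives 24 directly.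

**Step 9.** Facial discrimination may be insufficient, or its sense opposite, with this crowded di-ortho-substituted phenol. β-Hydride elimination of the π-allyl complex to a diene may also compete with cyclisation.

Fallback, setting out from 11 and returning at 15: Sharpless asymmetric epoxidation of the Z-allylic alcohol (Ti(OiPr)4, L-(+)-diethyl tartrate, tBuOOH, 4 Å molecular sieves, CH2Cl2, −20 °C, stoichiometric titanium because of the free phenol) should give benzyl 2-{2-hydroxy-3-{2-[(2R,3S)-3-(hydroxymethyl)-2-methyloxiran-2-yl]ethyl}-4-[(triisopropylsilyl)oxy]phenyl}acetate F5. Acid-promoted 6-exo opening of the epoxide at its tertiary carbon by the phenol, with inversion (camphorsulfonic acid, CH2Cl2, 0 °C), would give benzyl 2-{(2S)-2-[(1S)-1,2-dihydroxyethyl]-2-methyl-5-[(triisopropylsilyl)oxy]-3,4-dihydro-2H-chromen-8-yl}acetate F6. Glycol cleavage with NaIO4 in THF/H2O gives aldehyde 14, and NaBH4 reduction gives 15.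

**Step 4.** Formylation may be slow because C3 lies between the phenoxide oxygen and the bulky silyl ether, and prolonged heating with base may close the o-hydroxyphenylacetate back to its lactone.

Fallback, setting out from 4 and returning at 5: O-allylation (allyl bromide, K2CO3, acetone) would give benzyl 2-{2-(prop-2-en-1-yloxy)-4-[(triisopropylsilyl)oxy]phenyl}acetate F7. Aromatic Claisen rearrangement (N,N-diethylaniline, 190 °C) to the only free ortho position would give benzyl 2-{2-hydroxy-3-(prop-2-en-1-yl)-4-[(triisopropylsilyl)oxy]phenyl}acetate F8; any material that lactonises at this temperature is reopened as in step 3. Alkene isomerisation into conjugation (RuHCl(CO)(PPh3)3, toluene, 80 °C) would give benzyl 2-{2-hydroxy-3-[(1E)-prop-1-en-1-yl]-4-[(triisopropylsilyl)oxy]phenyl}acetate F9. Oxidative cleavage (OsO4 cat., NaIO4, 2,6-lutidine, dioxane/H2O) gives aldehyde 5.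

## Further compounds

F1 | step 14 | {(2S)-5-hydroxy-2-methyl-8-{2-oxo-2-[2,4,6-tris(benzyloxy)phenyl]ethyl}-3,4-dihydro-2H-chromen-2-yl}methyl acetate | C[C@@]1(COC(C)=O)CCc2c(O)ccc(CC(=O)c3c(OCc4ccccc4)cc(OCc4ccccc4)cc3OCc3ccccc3)c2O1
F2 | step 15 | [(2S)-5-acetoxy-8-(5,7-diacetoxy-4-oxo-4H-chromen-3-yl)-2-methyl-3,4-dihydro-2H-chromen-2-yl]methyl acetate | C[C@@]1(COC(C)=O)CCc2c(OC(C)=O)ccc(-c3coc4cc(OC(C)=O)cc(OC(C)=O)c4c3=O)c2O1
F3 | step 15 | [(2S)-5-acetoxy-4-bromo-8-(5,7-diacetoxy-4-oxo-4H-chromen-3-yl)-2-methyl-3,4-dihydro-2H-chromen-2-yl]methyl acetate (C4 epimers) | C[C@@]1(COC(C)=O)CC(Br)c2c(OC(C)=O)ccc(-c3coc4cc(OC(C)=O)cc(OC(C)=O)c4c3=O)c2O1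
F4 | step 15 | [(2S)-5-acetoxy-8-(5,7-diacetoxy-4-oxo-4H-chromen-3-yl)-2-methyl-2H-chromen-2-yl]methyl acetate | C[C@@]1(COC(C)=O)C=Cc2c(OC(C)=O)ccc(-c3coc4cc(OC(C)=O)cc(OC(C)=O)c4c3=O)c2O1
F5 | step 9 | benzyl 2-{2-hydroxy-3-{2-[(2R,3S)-3-(hydroxymethyl)-2-methyloxiran-2-yl]ethyl}-4-[(triisopropylsilyl)oxy]phenyl}acetate | C[C@]1(CCc2c(O)c(CC(=O)OCc3ccccc3)ccc2O[Si](C(C)C)(C(C)C)C(C)C)O[C@H]1CO
F6 | step 9 | benzyl 2-{(2S)-2-[(1S)-1,2-dihydroxyethyl]-2-methyl-5-[(triisopropylsilyl)oxy]-3,4-dihydro-2H-chromen-8-yl}acetate | C[C@@]1([C@@H](O)CO)CCc2c(O[Si](C(C)C)(C(C)C)C(C)C)ccc(CC(=O)OCc3ccccc3)c2O1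
F7 | step 4 | benzyl 2-{2-(prop-2-en-1-yloxy)-4-[(triisopropylsilyl)oxy]phenyl}acetate | C=CCOc1cc(O[Si](C(C)C)(C(C)C)C(C)C)ccc1CC(=O)OCc1ccccc1
F8 | step 4 | benzyl 2-{2-hydroxy-3-(prop-2-en-1-yl)-4-[(triisopropylsilyl)oxy]phenyl}acetate | C=CCc1c(O)c(CC(=O)OCc2ccccc2)ccc1O[Si](C(C)C)(C(C)C)C(C)C
F9 | step 4 | benzyl 2-{2-hydroxy-3-[(1E)-prop-1-en-1-yl]-4-[(triisopropylsilyl)oxy]phenyl}acetate | C/C=C/c1c(O)c(CC(=O)OCc2ccccc2)ccc1O[Si](C(C)C)(C(C)C)C(C)C
A1 | alternative 1 | (2S,4S)-8-bromo-2-methyl-5-[(triisopropylsilyl)oxy]-3,4-dihydro-2H-4,2-(epoxymethano)chromene | C[C@@]12CO[C@@H](C1)c1c(O[Si](C(C)C)(C(C)C)C(C)C)ccc(Br)c1O2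
A2 | alternative 2 | (2S)-2-{[(tert-butyldimethylsilyl)oxy]methyl}-8-chloro-5-(methoxymethoxy)-2-methyl-2H-chromene | C[C@@]1(CO[Si](C)(C)C(C)(C)C)C=Cc2c(OCOC)ccc(Cl)c2O1
A3 | alternative 3 | tert-butyl (2S)-8-bromo-5-(methoxymethoxy)-2-methyl-3,4-dihydro-2H-chromene-2-carboxylate | C[C@@]1(C(=O)OC(C)(C)C)CCc2c(OCOC)ccc(Br)c2O1
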